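**Plan**

Locants C1–C12 are those of acid 21 and are kept for all later compounds: C1 is the cyclobutane CH, C11 the quaternary carbon bearing CH3 and CH2O, and C12 the carbon that becomes the C11 methyl.

- **Cuts:** first the two angelate C–O bonds; then C1–C11 (cyclobutane CH to the quaternary carbon of the seven-membered ring), giving a cyclobutanone tosylhydrazone and a methylidene side chain; then both cyclobutane bonds C1–C6 and C2–C7 ([2+2]) to an acyclic vinylketene; the chain is cut at C4–C5 and C9–C10 (two aldol reactions).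
- **Forward:** C5–C9 enone + C10–C12 enal → aldol / Evans–Tishchenko → vinylogous aldol adds C1–C4 → ketene [2+2] builds the bicyclo[3.1.1]heptanone (four- and six-membered rings) → enone → radical closure of the seven-membered ring → desilylation and double angeloylation.
- **Enabling feature:** C1 is the one-carbon bridge between the bridgeheads C2 and C6, so it can be born as a ketene carbonyl. The C8–C11 chain hangs from the C7 bridge on the cyclobutane face opposite the C3–C5 enone bridge, directly under C1. The C11 methyl can come from =CH2 by hydrogen-atom transfer, so a tertiary C11 radical adds to C1=N and loss of N2 leaves C1–H.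
- **Stereochemistry:** C10 from a reagent-controlled boron aldol; C8 from the 1,3-anti Evans–Tishchenko reduction; C5 (temporary, later the enone C=O) from a catalyst-controlled vinylogous aldol. C5 steers the [2+2] (C2, C6, C7) through 1,3-allylic strain; C11 is set in the key step by C10, and C1 by the ring.

Key step: step 15

Remark: tosylhydrazones 25–28 are taken as E/Z mixtures about C=N; both isomers converge in step 15.

**Step 1**
Reactants: 1 allyloxy(tert-butyl)dimethylsilane; 2 3-methylbut-3-en-2-one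
Product: 3 (E)-5-((tert-butyldimethylsilyl)oxy)-3-methylpent-3-en-2-one
Conditions: second-generation Hoveyda–Grubbs catalyst (5 mol%), 2 in excess, CH2Cl2, 40 °C
Reagents that add atoms: none
Why: Olefin cross-metathesis of a terminal allyl ether with a 1,1-disubstituted enone that does not homodimerise should give the thermodynamically preferred (E)-trisubstituted enone.

**Step 2**
Reactants: 4 2-methylenepropane-1,3-diol
Product: 5 2-(((tert-butyldiphenylsilyl)oxy)methyl)prop-2-en-1-ol
Conditions: TBDPSCl (1 equiv), imidazole, 4 (3 equiv), THF, 0 °C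
Reagents that add atoms: tert-butyl(chloro)diphenylsilane, CC(C)(C)[Si](Cl)(c1ccccc1)c1ccccc1
Why: Statistical monosilylation of a symmetric diol used in excess is a routine silyl ether formation.

**Step 3**
Reactants: 5 2-(((tert-butyldiphenylsilyl)oxy)methyl)prop-2-en-1-ol
Product: 6 2-(((tert-butyldiphenylsilyl)oxy)methyl)acrylaldehyde
Conditions: MnO2, CH2Cl2, rt
Reagents that add atoms: none
Why: MnO2 oxidation is selective for the allylic alcohol and does not over-oxidise the enal.

**Step 4**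
Reactants: 3 (E)-5-((tert-butyldimethylsilyl)oxy)-3-methylpent-3-en-2-one; 6 2-(((tert-butyldiphenylsilyl)oxy)methyl)acrylaldehyde
Product: 9 (2E,6R)-1-((tert-butyldimethylsilyl)oxy)-7-(((tert-butyldiphenylsilyl)oxy)methyl)-6-hydroxy-3-methylocta-2,7-dien-4-one (C5–C12 fragment; 10R), via enol diisopinocampheylborinate 7 (not isolated), via boron aldolate 8 (not isolated)
Conditions: (−)-Ipc2BCl, Et3N, Et2O, 0 °C; then 6, −78 → −20 °C; H2O2, pH 7 buffer, MeOH, 0 °C
Reagents that add atoms: none
Why: Diisopinocampheylboron-mediated asymmetric aldol of a methyl ketone: only the methyl group of 3 can enolise, and the isopinocampheyl ligands are expected to direct the enol borinate to the Re face of aldehyde 6, which sets (10R).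

**Step 5**
Reactants: 9 (10R)-β-hydroxy enone
Product: 10 (3R,5R,6E)-8-((tert-butyldimethylsilyl)oxy)-2-(((tert-butyldiphenylsilyl)oxy)methyl)-5-hydroxy-6-methylocta-1,6-dien-3-yl acetate (8R,10R; 1,3-anti)
Conditions: CH3CHO (8 equiv), SmI2 (0.3 equiv), THF, −10 °C
Reagents that add atoms: acetaldehyde, CC=O
Why: Evans–Tishchenko reduction: the samarium-bound hemiacetal formed from O10–H and acetaldehyde delivers hydride intramolecularly to the C8 ketone through a chair-like six-membered transition state, which gives the 1,3-anti (8R) alcohol and leaves the acetyl group on O10, where the target carries its acetate.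

**Step 6**
Reactants: 10 (8R,10R)-hydroxy acetate
Product: 11 (3R,5R,6E)-5,8-bis((tert-butyldimethylsilyl)oxy)-2-(((tert-butyldiphenylsilyl)oxy)methyl)-6-methylocta-1,6-dien-3-yl acetate
Conditions: TBSOTf, 2,6-lutidine, CH2Cl2, −78 °C
Reagents that add atoms: tert-butyldimethylsilyl triflate, CC(C)(C)[Si](C)(C)OS(=O)(=O)C(F)(F)F
Why: Silyl triflate silylation of the secondary allylic alcohol is fast at low temperature, which should prevent 1,3-acetyl migration.

**Step 7**
Reactants: 11 bis-TBS ether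
Product: 12 (3R,5R,6E)-5-((tert-butyldimethylsilyl)oxy)-2-(((tert-butyldiphenylsilyl)oxy)methyl)-8-hydroxy-6-methylocta-1,6-dien-3-yl acetate
Conditions: HF·pyridine, pyridine, THF, 0 °C
Reagents that add atoms: none
Why: Buffered fluoride cleaves the primary allylic TBS ether much faster than the secondary TBS ether or the TBDPS ether (selective desilylation).

**Step 8**
Reactants: 12 C5 allylic alcohol
Product: 13 (3R,5R,6E)-5-((tert-butyldimethylsilyl)oxy)-2-(((tert-butyldiphenylsilyl)oxy)methyl)-6-methyl-8-oxoocta-1,6-dien-3-yl acetate (C5 enal)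
Conditions: MnO2, CH2Cl2, rt
Reagents that add atoms: none
Why: MnO2 allylic oxidation gives the (E)-enal without touching the acetate or silyl ethers.

**Step 9**
Reactants: 14 tert-butyl 3-methylbut-2-enoate
Product: 16 tert-butyl((1-(tert-butoxy)-3-methylbuta-1,3-dien-1-yl)oxy)dimethylsilane, via lithium dienolate 15 (not isolated)
Conditions: LiN(iPr)2, THF/DMPU, −78 °C; then TBSCl
Reagents that add atoms: tert-butyl(chloro)dimethylsilane, CC(C)(C)[Si](C)(C)Cl
Why: Kinetic γ-deprotonation of the senecioate and O-silylation of the dienolate gives the silyl dienol ether (silyl ketene acetal formation).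

**Step 10**
Reactants: 13 C5 enal; 16 silyl dienol ether
Product: 18 tert-butyl (2E,5S,6E,8R,10R)-10-acetoxy-8-((tert-butyldimethylsilyl)oxy)-11-(((tert-butyldiphenylsilyl)oxy)methyl)-5-hydroxy-3,7-dimethyldodeca-2,6,11-trienoate, via trichlorosilyl ether 17 (not isolated)
Conditions: SiCl4 (1.1 equiv), (S,S)-BINAM-derived bisphosphoramide (5 mol%), iPr2NEt (cat.), CH2Cl2, −78 °C; aq. NaHCO3
Reagents that add atoms: none
Why: Vinylogous Mukaiyama aldol under Lewis-base-activated SiCl4 catalysis: the bulky chiral silicon cation forces attack through the γ-carbon of 16, and the catalyst antipode is chosen for addition to the Si face of the enal, which sets the temporary (5S) carbinol with little influence from the remote C8 centre.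

**Step 11**
Reactants: 18 (5S)-hydroxy tert-butyl ester
Product: 21 (2E,5S,6E,8R,10R)-10-acetoxy-8-((tert-butyldimethylsilyl)oxy)-11-(((tert-butyldiphenylsilyl)oxy)methyl)-3,7-dimethyl-5-((triethylsilyl)oxy)dodeca-2,6,11-trienoic acid, via TES ether tert-butyl ester 19 (not isolated), via bis-TES ester 20 (not isolated)
Conditions: TESOTf (2.5 equiv), 2,6-lutidine, CH2Cl2, −78 → 0 °C; then THF/pH 5 buffer
Reagents that add atoms: triethylsilyl triflate, CC[Si](CC)(CC)OS(=O)(=O)C(F)(F)F
Why: The silyl triflate first silylates O5 and then cleaves the tert-butyl ester through its silyl ester (loss of isobutene), which hydrolyses on work-up; this non-hydrolytic ester cleavage spares the C10 acetate.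

**Step 12**
Reactants: 21 (5S)-silyloxy trienoic acid
Product: 24 (2R,5S,6R,7R,8R,10R)-cyclobutanone: 7-methyl-2-methylidene-4-(triethylsilyloxy)bicyclo[3.1.1]heptan-6-one carrying the C8–C12 chain on C7, via acid chloride 22 (not isolated), via vinylketene 23 (not isolated)
Conditions: 1-chloro-N,N,2-trimethylprop-1-en-1-amine, CH2Cl2, 0 °C; then slow addition to Et3N, toluene, 110 °C (high dilution)
Reagents that add atoms: none
Why: Intramolecular vinylketene–alkene [2+2] cycloaddition (ketene formed by 1,4-elimination of HCl through the C3 methyl): the electrophilic ketene carbon C1 bonds to C6 and C2 to the more substituted C7, suprafacial addition to the (E)-alkene places the C7 methyl syn to the C3–C5 bridge and the C8 chain toward the carbonyl bridge, and the C5 stereocentre fixes the alkene face through 1,3-allylic strain (C5–H eclipses the C7 methyl, the tether adds anti to OTES), which sets C2, C6 and C7.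

**Step 13**
Reactants: 24 cyclobutanone
Product: 26 (2R,5S,6S,7R,8R,10R)-C5-hydroxy cyclobutanone tosylhydrazone, via TES-protected tosylhydrazone 25 (not isolated)
Conditions: TsNHNH2, MeOH/THF, rt; then PPTS, rt
Reagents that add atoms: p-toluenesulfonohydrazide, Cc1ccc(cc1)S(=O)(=O)NN
Why: Hydrazone condensation on the strained, unhindered cyclobutanone, then acid-catalysed methanolysis of the secondary TES ether, which is far more labile than the hindered secondary TBS ether and the TBDPS ether.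

**Step 14**
Reactants: 26 C5-hydroxy tosylhydrazone
Product: 28 (2R,6S,7R,8R,10R)-enone tosylhydrazone (C5 ketone, C3=C4, C3 methyl), via deconjugated enone hydrazone 27 (not isolated)
Conditions: SO3·pyridine, DMSO, iPr2NEt, CH2Cl2, 0 °C → rt; then DBU (0.2 equiv), rt
Reagents that add atoms: none
Why: Parikh–Doering oxidation gives the β,γ-unsaturated ketone, whose doubly activated C4 methylene is deprotonated by DBU so that the exocyclic alkene moves into conjugation; C1 is masked as its hydrazone, so no strained β-diketone is ever present.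

**Step 15**
Reactants: 28 enone tosylhydrazone
Product: 31 (1S,2R,6R,7R,8R,10R,11S)-tricyclic enone with C8–OTBS, C10–OAc and C11–CH2OTBDPS, via cyclised N-tosylhydrazide 29 (not isolated), via monoalkyl diazene 30 (not isolated)
Conditions: Fe(acac)3 (0.3 equiv), PhSiH3 (3 equiv), EtOH/THF, 60 °C; then Et3N, 75 °C
Reagents that add atoms: none
Why: An iron hydride formed from Fe(acac)3 and PhSiH3 transfers a hydrogen atom to the terminal CH2 (C12) of the electron-rich 1,1-disubstituted alkene, and the resulting tertiary C11 radical adds to the strained C1=N carbon; the hydrazinyl radical is reduced to hydrazide 29, Et3N eliminates p-toluenesulfinate to diazene 30, and loss of N2 leaves C1–H. The closest known reaction type is the metal-hydride hydrogen-atom-transfer reductive coupling of unactivated alkenes with ketone sulfonylhydrazones, known inter- and intramolecularly. The seven-membered ring closes in 7-exo-trig mode onto C=N, helped by the quaternary C7 and the cyclobutane, which hold C8–C11 under C1 on the face opposite the C3–C5 bridge, and by relief of the sp2 strain in the four-membered ring. C1 can only be attacked from that lower face, so its hydrogen necessarily ends up syn to the enone bridge; C11 is controlled by the adjacent C10 acetoxy centre, the bulky CH2OTBDPS group taking the side of C10–H and the new methyl the side of C10–OAc in the forming ring, which should give (11S). The step needs hydrogen-atom transfer to the methylidene group and not to the enone, which is secured because C3=C4 is electron-poor and trisubstituted and because the exocyclic C3 methylene was already conjugated in step 14; the enone lies on the other face of the cyclobutane, out of reach of the C11 radical.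

**Step 16**
Reactants: 31 tricyclic bis-silyl ether
Product: 32 (1S,2R,6R,7R,8R,10R,11S)-C8,C11-CH2 diol with C10 acetate
Conditions: Bu4NF, AcOH (1:1), THF, 0 → 45 °C
Reagents that add atoms: none
Why: Fluoride desilylation buffered with acetic acid removes both silyl ethers while suppressing base-induced migration or loss of the C10 acetate.

**Step 17**
Reactants: 32 diol
Product: 33 CNP0364726.1 (C8 and C11-CH2 bis-angelate, C10 acetate)
Conditions: angelic acid, 2,4,6-trichlorobenzoyl chloride, Et3N, toluene, rt; then 32, 80 °C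
Reagents that add atoms: angelic acid, C/C=C(/C)C(=O)O
Why: Yamaguchi-type esterification with the preformed mixed anhydride, run without a nucleophilic catalyst, should acylate the primary and the hindered secondary hydroxyl while keeping the (Z)-geometry of the angeloyl groups.

**Compound list**

1 | allyloxy(tert-butyl)dimethylsilane | C=CCO[Si](C)(C)C(C)(C)C | starting material
2 | 3-methylbut-3-en-2-one | CC(=O)C(C)=C | starting material
3 | (E)-5-((tert-butyldimethylsilyl)oxy)-3-methylpent-3-en-2-one | CC(=O)/C(C)=C/CO[Si](C)(C)C(C)(C)C | intermediate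
4 | 2-methylenepropane-1,3-diol | C=C(CO)CO | starting material
5 | 2-(((tert-butyldiphenylsilyl)oxy)methyl)prop-2-en-1-ol | C=C(CO)CO[Si](c1ccccc1)(c1ccccc1)C(C)(C)C | intermediate
6 | 2-(((tert-butyldiphenylsilyl)oxy)methyl)acrylaldehyde | C=C(C=O)CO[Si](c1ccccc1)(c1ccccc1)C(C)(C)C | intermediate
7 | enol diisopinocampheylborinate of 3 | C=C(OB([C@@H]1C[C@@H]2C[C@H]([C@H]1C)C2(C)C)[C@@H]1C[C@@H]2C[C@H]([C@H]1C)C2(C)C)/C(C)=C/CO[Si](C)(C)C(C)(C)C | intermediate
8 | diisopinocampheylboron aldolate (boron on O10) | O=C(C[C@@H](OB([C@@H]1C[C@@H]2C[C@H]([C@H]1C)C2(C)C)[C@@H]1C[C@@H]2C[C@H]([C@H]1C)C2(C)C)C(=C)CO[Si](c1ccccc1)(c1ccccc1)C(C)(C)C)/C(C)=C/CO[Si](C)(C)C(C)(C)C | intermediate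
9 | (2E,6R)-1-((tert-butyldimethylsilyl)oxy)-7-(((tert-butyldiphenylsilyl)oxy)methyl)-6-hydroxy-3-methylocta-2,7-dien-4-one | O=C(C[C@@H](O)C(=C)CO[Si](c1ccccc1)(c1ccccc1)C(C)(C)C)/C(C)=C/CO[Si](C)(C)C(C)(C)C | intermediate
10 | (3R,5R,6E)-8-((tert-butyldimethylsilyl)oxy)-2-(((tert-butyldiphenylsilyl)oxy)methyl)-5-hydroxy-6-methylocta-1,6-dien-3-yl acetate | CC(C)(C)[Si](C)(C)OC/C=C(C)/[C@H](O)C[C@@H](OC(C)=O)C(=C)CO[Si](c1ccccc1)(c1ccccc1)C(C)(C)C | intermediate
11 | (3R,5R,6E)-5,8-bis((tert-butyldimethylsilyl)oxy)-2-(((tert-butyldiphenylsilyl)oxy)methyl)-6-methylocta-1,6-dien-3-yl acetate | CC(C)(C)[Si](C)(C)OC/C=C(C)/[C@H](O[Si](C)(C)C(C)(C)C)C[C@@H](OC(C)=O)C(=C)CO[Si](c1ccccc1)(c1ccccc1)C(C)(C)C | intermediate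
12 | (3R,5R,6E)-5-((tert-butyldimethylsilyl)oxy)-2-(((tert-butyldiphenylsilyl)oxy)methyl)-8-hydroxy-6-methylocta-1,6-dien-3-yl acetate | OC/C=C(C)/[C@H](O[Si](C)(C)C(C)(C)C)C[C@@H](OC(C)=O)C(=C)CO[Si](c1ccccc1)(c1ccccc1)C(C)(C)C | intermediate
13 | (3R,5R,6E)-5-((tert-butyldimethylsilyl)oxy)-2-(((tert-butyldiphenylsilyl)oxy)methyl)-6-methyl-8-oxoocta-1,6-dien-3-yl acetate | O=C/C=C(C)/[C@H](O[Si](C)(C)C(C)(C)C)C[C@@H](OC(C)=O)C(=C)CO[Si](c1ccccc1)(c1ccccc1)C(C)(C)C | intermediate
14 | tert-butyl 3-methylbut-2-enoate | CC(C)=CC(=O)OC(C)(C)C | starting material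
15 | lithium dienolate of 14 | [Li]OC(OC(C)(C)C)=CC(C)=C | intermediate
16 | tert-butyl((1-(tert-butoxy)-3-methylbuta-1,3-dien-1-yl)oxy)dimethylsilane | C=C(C)C=C(OC(C)(C)C)O[Si](C)(C)C(C)(C)C | intermediate
17 | 5-O-trichlorosilyl ether of 18 | CC(C)(C)OC(=O)/C=C(C)/C[C@H](O[Si](Cl)(Cl)Cl)/C=C(C)/[C@H](O[Si](C)(C)C(C)(C)C)C[C@@H](OC(C)=O)C(=C)CO[Si](c1ccccc1)(c1ccccc1)C(C)(C)C | intermediate
18 | tert-butyl (2E,5S,6E,8R,10R)-10-acetoxy-8-((tert-butyldimethylsilyl)oxy)-11-(((tert-butyldiphenylsilyl)oxy)methyl)-5-hydroxy-3,7-dimethyldodeca-2,6,11-trienoate | CC(C)(C)OC(=O)/C=C(C)/C[C@H](O)/C=C(C)/[C@H](O[Si](C)(C)C(C)(C)C)C[C@@H](OC(C)=O)C(=C)CO[Si](c1ccccc1)(c1ccccc1)C(C)(C)C | intermediate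
19 | 5-O-triethylsilyl ether of 18 | CC(C)(C)OC(=O)/C=C(C)/C[C@H](O[Si](CC)(CC)CC)/C=C(C)/[C@H](O[Si](C)(C)C(C)(C)C)C[C@@H](OC(C)=O)C(=C)CO[Si](c1ccccc1)(c1ccccc1)C(C)(C)C | intermediate
20 | triethylsilyl ester of 21 | CC[Si](CC)(CC)OC(=O)/C=C(C)/C[C@H](O[Si](CC)(CC)CC)/C=C(C)/[C@H](O[Si](C)(C)C(C)(C)C)C[C@@H](OC(C)=O)C(=C)CO[Si](c1ccccc1)(c1ccccc1)C(C)(C)C | intermediate
21 | (2E,5S,6E,8R,10R)-10-acetoxy-8-((tert-butyldimethylsilyl)oxy)-11-(((tert-butyldiphenylsilyl)oxy)methyl)-3,7-dimethyl-5-((triethylsilyl)oxy)dodeca-2,6,11-trienoic acid | OC(=O)/C=C(C)/C[C@H](O[Si](CC)(CC)CC)/C=C(C)/[C@H](O[Si](C)(C)C(C)(C)C)C[C@@H](OC(C)=O)C(=C)CO[Si](c1ccccc1)(c1ccccc1)C(C)(C)C | intermediate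
22 | acid chloride of 21 | ClC(=O)/C=C(C)/C[C@H](O[Si](CC)(CC)CC)/C=C(C)/[C@H](O[Si](C)(C)C(C)(C)C)C[C@@H](OC(C)=O)C(=C)CO[Si](c1ccccc1)(c1ccccc1)C(C)(C)C | intermediate
23 | vinylketene (C1 ketene, C3 methylidene) | O=C=CC(=C)C[C@H](O[Si](CC)(CC)CC)/C=C(C)/[C@H](O[Si](C)(C)C(C)(C)C)C[C@@H](OC(C)=O)C(=C)CO[Si](c1ccccc1)(c1ccccc1)C(C)(C)C | intermediate
24 | (2R,5S,6R,7R,8R,10R)-cyclobutanone: 7-methyl-2-methylidene-4-(triethylsilyloxy)bicyclo[3.1.1]heptan-6-one with the C8–C12 chain on C7 | O=C1[C@H]2[C@@H](O[Si](CC)(CC)CC)CC(=C)[C@@H]1[C@@]2(C)[C@H](O[Si](C)(C)C(C)(C)C)C[C@@H](OC(C)=O)C(=C)CO[Si](c1ccccc1)(c1ccccc1)C(C)(C)C | intermediate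
25 | tosylhydrazone of 24 | Cc1ccc(cc1)S(=O)(=O)NN=C1[C@H]2[C@@H](O[Si](CC)(CC)CC)CC(=C)[C@@H]1[C@@]2(C)[C@H](O[Si](C)(C)C(C)(C)C)C[C@@H](OC(C)=O)C(=C)CO[Si](c1ccccc1)(c1ccccc1)C(C)(C)C | intermediate
26 | (2R,5S,6S,7R,8R,10R)-C5-hydroxy tosylhydrazone | Cc1ccc(cc1)S(=O)(=O)NN=C1[C@H]2[C@@H](O)CC(=C)[C@@H]1[C@@]2(C)[C@H](O[Si](C)(C)C(C)(C)C)C[C@@H](OC(C)=O)C(=C)CO[Si](c1ccccc1)(c1ccccc1)C(C)(C)C | intermediate
27 | (2R,6S,7R,8R,10R)-C5-keto, C3-methylidene tosylhydrazone | Cc1ccc(cc1)S(=O)(=O)NN=C1[C@H]2C(=O)CC(=C)[C@@H]1[C@@]2(C)[C@H](O[Si](C)(C)C(C)(C)C)C[C@@H](OC(C)=O)C(=C)CO[Si](c1ccccc1)(c1ccccc1)C(C)(C)C | intermediate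
28 | (2R,6S,7R,8R,10R)-enone tosylhydrazone | Cc1ccc(cc1)S(=O)(=O)NN=C1[C@H]2C(=O)C=C(C)[C@@H]1[C@@]2(C)[C@H](O[Si](C)(C)C(C)(C)C)C[C@@H](OC(C)=O)C(=C)CO[Si](c1ccccc1)(c1ccccc1)C(C)(C)C | intermediate
29 | tricyclic N'-tosylhydrazide (N on C1, anti to C11) | CC(C)(C)[Si](c1ccccc1)(c1ccccc1)OC[C@]1(C)[C@]2(NNS(=O)(=O)c4ccc(C)cc4)[C@H]3C(=O)C=C(C)[C@@H]2[C@@]3(C)[C@H](O[Si](C)(C)C(C)(C)C)C[C@H]1OC(C)=O | intermediate
30 | tricyclic monoalkyl diazene | CC(C)(C)[Si](c1ccccc1)(c1ccccc1)OC[C@]1(C)[C@]2(N=N)[C@H]3C(=O)C=C(C)[C@@H]2[C@@]3(C)[C@H](O[Si](C)(C)C(C)(C)C)C[C@H]1OC(C)=O | intermediate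
31 | (1S,2R,6R,7R,8R,10R,11S)-tricyclic enone, C8–OTBS, C10–OAc, C11–CH2OTBDPS | CC(C)(C)[Si](c1ccccc1)(c1ccccc1)OC[C@]1(C)[C@@H]2[C@H]3C(=O)C=C(C)[C@@H]2[C@@]3(C)[C@H](O[Si](C)(C)C(C)(C)C)C[C@H]1OC(C)=O | intermediate
32 | (1S,2R,6R,7R,8R,10R,11S)-tricyclic enone diol, C10–OAc | OC[C@]1(C)[C@@H]2[C@H]3C(=O)C=C(C)[C@@H]2[C@@]3(C)[C@H](O)C[C@H]1OC(C)=O | intermediate
33 | CNP0364726.1 | C/C=C(/C)C(=O)OC[C@]1(C)[C@@H]2[C@H]3C(=O)C=C(C)[C@@H]2[C@@]3(C)[C@H](OC(=O)/C(C)=C\C)C[C@H]1OC(C)=O | target

**Summary**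

Total step count: 17. Longest linear sequence: 15 steps (steps 2–8 and 10–17, starting from diol 4).

Steps most likely to fail:

1. Step 15. The tertiary C11 radical may be reduced (alkene hydrogenation) before the slow seven-membered ring closure, and facial discrimination at C11 may be incomplete. Fallback: the radical is generated in a separate operation and cyclised in a dilute chain process that gives it a longer lifetime. Setting out from 28, Markovnikov hydrobromination (Co(acac)2, t-BuOOH, Et3SiH, TsBr, n-PrOH) should give the tertiary bromide F1 (both C11 epimers serve). Bromine-atom abstraction with Bu3SnH/AIBN (benzene, 80 °C, syringe pump) then closes the ring onto the tosylhydrazone to give 29. Et3N/MeOH at 65 °C takes 29 through 30, and the route is rejoined at 31.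

2. Step 12. The cycloaddition may be slow at an alkene that carries two allylic silyloxy groups, allowing ketene oligomerisation or loss of regio- and facial control. Fallback: the ketene is replaced by a more electrophilic keteniminium ion. Setting out from 21, amide coupling with pyrrolidine gives the pyrrolidine amide F2. Tf2O and 2,4,6-collidine (ClCH2CH2Cl, 80 °C) convert it to the vinylketeniminium triflate F3, which should close under the same C5 control to the cyclobutaniminium triflate F4. Aqueous NaHCO3 hydrolysis returns to the route at 24.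

3. Step 17. The angeloyl groups may isomerise from Z to E (tiglate) during the slow acylation of the hindered C8 hydroxyl, and the C10 acetyl group may migrate under heating with base. Fallback: the Z-alkene is built on the ester and not carried through the acylation. Setting out from 32, esterification of both hydroxyls with 2-[bis(2,2,2-trifluoroethoxy)phosphoryl]propanoic acid (DCC, DMAP, CH2Cl2, rt) gives the bis(phosphonopropionate) F5. A double Still–Gennari olefination with acetaldehyde (KN(SiMe3)2, 18-crown-6, THF, −78 °C) should form both (Z)-2-methylbut-2-enoates and rejoins the route at 33.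

**Further compounds**

F1 | step 15 | C11 tertiary bromide of 28 (C11 epimers) | Cc1ccc(cc1)S(=O)(=O)NN=C1[C@H]2C(=O)C=C(C)[C@@H]1[C@@]2(C)[C@H](O[Si](C)(C)C(C)(C)C)C[C@@H](OC(C)=O)C(C)(Br)CO[Si](c1ccccc1)(c1ccccc1)C(C)(C)C
F2 | step 12 | pyrrolidine amide of 21 | O=C(N1CCCC1)/C=C(C)/C[C@H](O[Si](CC)(CC)CC)/C=C(C)/[C@H](O[Si](C)(C)C(C)(C)C)C[C@@H](OC(C)=O)C(=C)CO[Si](c1ccccc1)(c1ccccc1)C(C)(C)C
F3 | step 12 | vinylketeniminium triflate | C1CC[N+](C1)=C=CC(=C)C[C@H](O[Si](CC)(CC)CC)/C=C(C)/[C@H](O[Si](C)(C)C(C)(C)C)C[C@@H](OC(C)=O)C(=C)CO[Si](c1ccccc1)(c1ccccc1)C(C)(C)C.[O-]S(=O)(=O)C(F)(F)F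
F4 | step 12 | cyclobutaniminium triflate (iminium of 24) | C1CC[N+](C1)=C1[C@H]2[C@@H](O[Si](CC)(CC)CC)CC(=C)[C@@H]1[C@@]2(C)[C@H](O[Si](C)(C)C(C)(C)C)C[C@@H](OC(C)=O)C(=C)CO[Si](c1ccccc1)(c1ccccc1)C(C)(C)C.[O-]S(=O)(=O)C(F)(F)F
F5 | step 17 | bis(2-(bis(2,2,2-trifluoroethoxy)phosphoryl)propanoate) of 32 | CC(C(=O)OC[C@]1(C)[C@@H]2[C@H]3C(=O)C=C(C)[C@@H]2[C@@]3(C)[C@H](OC(=O)C(C)P(=O)(OCC(F)(F)F)OCC(F)(F)F)C[C@H]1OC(C)=O)P(=O)(OCC(F)(F)F)OCC(F)(F)F
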